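**Retrosynthetic overview**
1. The target comes from O-debenzylation, O-methylation and OH-directed ortho/para dibromination of a 2-aryloxyphenol. Its other ring already carries all four Br and an O-benzyl group, so no bromination has to choose between the rings.
2. That phenol ring (ring A) comes from dehydrogenation of a 6-aryloxycyclohex-2-enone, itself made by intramolecular aldol condensation and decarboxylation of a 1,5-keto aldehyde.
3. The key C–C bond is an intermolecular Michael addition of a tert-butyl 2-aryloxyacetoacetate to acrolein (C3 + C3 for ring A).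
4. The donor comes from Williamson etherification of mono-O-benzyl tetrabromocatechol with tert-butyl 2-chloroacetoacetate. The ether C–O bond is therefore made at sp3 carbon, with no Cu or Pd near C–Br bonds.
5. Ring order: ring B is aromatic from the start (catechol, perbrominated first). Ring A is the only ring formed; it is closed by aldol condensation and aromatised late.

Assumption: the target has no stereocentre and no configurationally stable axis, so it is achiral and there is no enantiomer to select. The sp3 stereocentres of the ring-A precursors are carried racemic and vanish on aromatisation.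

**Step 1**
Reactants: 1 catechol (benzene-1,2-diol)
Product: 2 3,4,5,6-tetrabromobenzene-1,2-diol (tetrabromocatechol)
Conditions: Br2 (4.4 equiv), AcOH, 15 °C to 60 °C
Reagents that add atoms: bromine, BrBr
Why: Exhaustive electrophilic aromatic bromination works because every free position is ortho or para to an OH, and the product crystallises from the acid.

**Step 2**
Reactants: 2 3,4,5,6-tetrabromobenzene-1,2-diol
Product: 3 2-(benzyloxy)-3,4,5,6-tetrabromophenol
Conditions: K2CO3 (1.1 equiv), BnBr (0.95 equiv, slow addition), DMF, N2, 0 °C to rt; acidic work-up, unreacted 2 recovered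
Reagents that add atoms: benzyl bromide, BrCc1ccccc1
Why: In this Williamson mono-etherification with limiting halide, the hindered phenoxide of 3 reacts more slowly than the catecholate, so the mono-ether dominates and is separable from the diol and the neutral diether.

**Step 3**
Reactants: 4 tert-butyl acetoacetate (tert-butyl 3-oxobutanoate)
Product: 5 tert-butyl 2-chloro-3-oxobutanoate
Conditions: SO2Cl2 (1.0 equiv), CH2Cl2, 0 °C to rt
Reagents that add atoms: sulfuryl chloride, O=S(=O)(Cl)Cl
Why: Electrophilic alpha-chlorination of the enol of a beta-keto ester stops cleanly at the monochloride, and the new stereocentre is racemic and configurationally labile.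

**Step 4**
Reactants: 3 2-(benzyloxy)-3,4,5,6-tetrabromophenol; 5 tert-butyl 2-chloro-3-oxobutanoate
Product: 6 tert-butyl 2-[2-(benzyloxy)-3,4,5,6-tetrabromophenoxy]-3-oxobutanoate
Conditions: K2CO3 (1.0 equiv), DMF, rt, 30 min; then 5 (1.2 equiv), 50 °C
Reagents that add atoms: none
Why: This is an SN2 Williamson etherification at a chloride activated by two carbonyls, the weakly basic phenoxide (pKa about 6) does not enolise 5 or 6, and the stereocentre is racemic and labile.

**Step 5 (key step)**
Reactants: 6 tert-butyl 2-[2-(benzyloxy)-3,4,5,6-tetrabromophenoxy]-3-oxobutanoate; 7 acrolein (prop-2-enal)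
Product: 8 tert-butyl 2-acetyl-2-[2-(benzyloxy)-3,4,5,6-tetrabromophenoxy]-5-oxopentanoate
Conditions: acrolein (1.5 equiv, freshly distilled), Et3N (10 mol %), CH2Cl2, 0 °C to rt
Reagents that add atoms: none
Why: In this intermolecular Michael addition the acidic 2-aryloxy beta-keto ester adds under amine catalysis to the smallest and most reactive enal, and the quaternary centre forms racemic and is erased later.

**Step 6**
Reactants: 8 tert-butyl 2-acetyl-2-[2-(benzyloxy)-3,4,5,6-tetrabromophenoxy]-5-oxopentanoate
Product: 12 6-[2-(benzyloxy)-3,4,5,6-tetrabromophenoxy]cyclohex-2-en-1-one, via ketol ester 9 (not isolated), via enone ester 10 (not isolated), via keto acid 11 (not isolated)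
Conditions: p-TsOH·H2O (20 mol %), toluene, 80 °C
Reagents that add atoms: none
Why: This is an acid-catalysed intramolecular aldol condensation in which only the methyl-ketone enol attacking CHO gives a six-membered ring, followed by tert-butyl ester acidolysis and beta-keto acid decarboxylation, with C6 racemic.

**Step 7**
Reactants: 12 6-[2-(benzyloxy)-3,4,5,6-tetrabromophenoxy]cyclohex-2-en-1-one
Product: 13 2-[2-(benzyloxy)-3,4,5,6-tetrabromophenoxy]phenol
Conditions: DDQ (1.3 equiv), 1,4-dioxane, 90 °C
Reagents that add atoms: none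
Why: In this DDQ dehydrogenative aromatisation, hydride abstraction from the dienol gives a hydroxyarenium ion that loses the C6 proton, which removes the last stereocentre and leaves the electron-poor benzyl ether and the C–Br bonds untouched.

**Step 8**
Reactants: 13 2-[2-(benzyloxy)-3,4,5,6-tetrabromophenoxy]phenol
Product: 14 2-[2-(benzyloxy)-3,4,5,6-tetrabromophenoxy]-4,6-dibromophenol
Conditions: Br2 (2.1 equiv), NaOAc (2.5 equiv), AcOH/CH2Cl2, 0 °C to rt
Reagents that add atoms: bromine, BrBr
Why: In this electrophilic aromatic bromination the free OH directs Br only to its ortho and para positions, ring B has no free position, the benzyl ring is unactivated, and the buffer protects the benzyl ether from HBr.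

**Step 9**
Reactants: 14 2-[2-(benzyloxy)-3,4,5,6-tetrabromophenoxy]-4,6-dibromophenol
Product: 15 1-(benzyloxy)-2,3,4,5-tetrabromo-6-(3,5-dibromo-2-methoxyphenoxy)benzene
Conditions: MeI (1.5 equiv), K2CO3 (1.5 equiv), DMF, rt
Reagents that add atoms: iodomethane, CI
Why: Williamson O-methylation hits the only free, acidic phenol with a small electrophile, as in the routine methylation of 2,4,6-tribromophenol.

**Step 10**
Reactants: 15 1-(benzyloxy)-2,3,4,5-tetrabromo-6-(3,5-dibromo-2-methoxyphenoxy)benzene
Product: 16 3,4,5,6-tetrabromo-2-(3,5-dibromo-2-methoxyphenoxy)phenol (target)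
Conditions: BCl3 (2.5 equiv), pentamethylbenzene (3 equiv), CH2Cl2, −78 °C; then H2O
Reagents that add atoms: none
Why: Lewis-acid debenzylation with a non-basic cation scavenger (Friedel–Crafts capture of the benzyl cation) cleaves the benzyl ether at −78 °C, where the aryl methyl ether, the diaryl ether and the C–Br bonds are inert, and no reductive conditions are needed.

**Compound list**
1 | catechol (benzene-1,2-diol) | Oc1ccccc1O | starting material
2 | 3,4,5,6-tetrabromobenzene-1,2-diol | Oc1c(O)c(Br)c(Br)c(Br)c1Br | intermediate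
3 | 2-(benzyloxy)-3,4,5,6-tetrabromophenol | Oc1c(OCc2ccccc2)c(Br)c(Br)c(Br)c1Br | intermediate
4 | tert-butyl acetoacetate | CC(=O)CC(=O)OC(C)(C)C | starting material
5 | tert-butyl 2-chloro-3-oxobutanoate (racemic) | CC(=O)C(Cl)C(=O)OC(C)(C)C | intermediate
6 | tert-butyl 2-[2-(benzyloxy)-3,4,5,6-tetrabromophenoxy]-3-oxobutanoate (racemic) | CC(=O)C(Oc1c(OCc2ccccc2)c(Br)c(Br)c(Br)c1Br)C(=O)OC(C)(C)C | intermediate
7 | acrolein (prop-2-enal) | C=CC=O | starting material
8 | tert-butyl 2-acetyl-2-[2-(benzyloxy)-3,4,5,6-tetrabromophenoxy]-5-oxopentanoate (racemic) | CC(=O)C(CCC=O)(Oc1c(OCc2ccccc2)c(Br)c(Br)c(Br)c1Br)C(=O)OC(C)(C)C | intermediate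
9 | tert-butyl 1-[2-(benzyloxy)-3,4,5,6-tetrabromophenoxy]-4-hydroxy-2-oxocyclohexane-1-carboxylate (racemic diastereomer mixture, not isolated) | O=C1CC(O)CCC1(Oc2c(OCc3ccccc3)c(Br)c(Br)c(Br)c2Br)C(=O)OC(C)(C)C | intermediate
10 | tert-butyl 1-[2-(benzyloxy)-3,4,5,6-tetrabromophenoxy]-2-oxocyclohex-3-ene-1-carboxylate (racemic, not isolated) | O=C1C=CCCC1(Oc2c(OCc3ccccc3)c(Br)c(Br)c(Br)c2Br)C(=O)OC(C)(C)C | intermediate
11 | 1-[2-(benzyloxy)-3,4,5,6-tetrabromophenoxy]-2-oxocyclohex-3-ene-1-carboxylic acid (racemic, not isolated) | O=C1C=CCCC1(Oc2c(OCc3ccccc3)c(Br)c(Br)c(Br)c2Br)C(=O)O | intermediate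
12 | 6-[2-(benzyloxy)-3,4,5,6-tetrabromophenoxy]cyclohex-2-en-1-one (racemic) | O=C1C=CCCC1Oc2c(OCc3ccccc3)c(Br)c(Br)c(Br)c2Br | intermediate
13 | 2-[2-(benzyloxy)-3,4,5,6-tetrabromophenoxy]phenol | Oc1ccccc1Oc2c(OCc3ccccc3)c(Br)c(Br)c(Br)c2Br | intermediate
14 | 2-[2-(benzyloxy)-3,4,5,6-tetrabromophenoxy]-4,6-dibromophenol | Oc1c(Br)cc(Br)cc1Oc2c(OCc3ccccc3)c(Br)c(Br)c(Br)c2Br | intermediate
15 | 1-(benzyloxy)-2,3,4,5-tetrabromo-6-(3,5-dibromo-2-methoxyphenoxy)benzene | COc1c(Br)cc(Br)cc1Oc2c(OCc3ccccc3)c(Br)c(Br)c(Br)c2Br | intermediate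
16 | 3,4,5,6-tetrabromo-2-(3,5-dibromo-2-methoxyphenoxy)phenol (achiral) | COc1c(Br)cc(Br)cc1Oc1c(O)c(Br)c(Br)c(Br)c1Br | target

**Totals**
Total step count: 10.
Longest linear sequence: 9 steps (1 → 2 → 3 → 6 → 8 → 12 → 13 → 14 → 15 → 16). Step 3 is the side branch.

**Three steps most likely to fail**

Step 4. The phenoxide of 3 is di-ortho-substituted and a weak nucleophile, and 5 is base-sensitive, so the displacement may stall or 5 may self-condense. The fallback sets out from 4 and 3 and comes back at 6. It does not need the phenoxide to act as a nucleophile. Regitz diazo transfer onto 4 (p-acetamidobenzenesulfonyl azide, Et3N, MeCN, rt) gives tert-butyl 2-diazo-3-oxobutanoate F1. Slow addition of this to 3 with Rh2(OAc)4 (1 mol %) in CH2Cl2 at reflux gives 6 by rhodium-carbenoid O–H insertion. Acidic phenols are good substrates for this reaction.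

Step 6. Hot sulfonic acid may expel the good leaving group 3 from 12 or 10, because loss of ArOH also aromatises the new ring. The fallback sets out from 8 and comes back at 12. It separates the events so that no hot acid is used. TFA/CH2Cl2 at rt cleaves the ester to 2-acetyl-2-[2-(benzyloxy)-3,4,5,6-tetrabromophenoxy]-5-oxopentanoic acid F2. This acid decarboxylates on warming to 40 °C to 4-[2-(benzyloxy)-3,4,5,6-tetrabromophenoxy]-5-oxohexanal F3. The less crowded keto aldehyde is then closed at rt by iminium-type (Mannich–elimination) aldol condensation with pyrrolidine/AcOH (20 mol % each) in CH2Cl2. Only the six-membered closure is geometrically possible.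

Step 7. DDQ dehydrogenation of a simple cyclohexenone can be sluggish, and loss of ArOH competes. The fallback sets out from 12 and comes back at 14, skipping the isolation of 13. It replaces hydride abstraction with halogenation–dehydrohalogenation. CuBr2 (4.5 equiv)/LiBr in MeCN at reflux brominates the alpha' position to give 6-[2-(benzyloxy)-3,4,5,6-tetrabromophenoxy]-6-bromocyclohex-2-en-1-one F4. This loses HBr and tautomerises to 13. Excess CuBr2 carries part of 13 on to 2-[2-(benzyloxy)-3,4,5,6-tetrabromophenoxy]-4-bromophenol F5. Every position this chemistry can brominate carries Br in 14. The crude mixture is therefore treated with Br2/NaOAc as in step 8 and converges on 14.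

**Further compounds**
F1 | step 4 | tert-butyl 2-diazo-3-oxobutanoate | CC(=O)C(=[N+]=[N-])C(=O)OC(C)(C)C
F2 | step 6 | 2-acetyl-2-[2-(benzyloxy)-3,4,5,6-tetrabromophenoxy]-5-oxopentanoic acid (racemic) | CC(=O)C(CCC=O)(Oc1c(OCc2ccccc2)c(Br)c(Br)c(Br)c1Br)C(=O)O
F3 | step 6 | 4-[2-(benzyloxy)-3,4,5,6-tetrabromophenoxy]-5-oxohexanal (racemic) | CC(=O)C(CCC=O)Oc1c(OCc2ccccc2)c(Br)c(Br)c(Br)c1Br
F4 | step 7 | 6-[2-(benzyloxy)-3,4,5,6-tetrabromophenoxy]-6-bromocyclohex-2-en-1-one (racemic) | O=C1C=CCCC1(Br)Oc2c(OCc3ccccc3)c(Br)c(Br)c(Br)c2Br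
F5 | step 7 | 2-[2-(benzyloxy)-3,4,5,6-tetrabromophenoxy]-4-bromophenol | Oc1ccc(Br)cc1Oc2c(OCc3ccccc3)c(Br)c(Br)c(Br)c2Br
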